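Numbering: butenolide C1(=O)–C4, chain C5–C11 (C7=C8, C10=C11), tetrahydrofuran C12–C15 (ring O joins C12 and C15), lactone C16–C19. The retrosynthesis cuts C9–C10 (allyl–alkenyl Stille), then C10–C11 (alkyne homologation of a C11 aldehyde), the lactone O–C19 bond, the ring O–C15 and C16–O bonds together, and last C13–C14 (sulfone anion plus epoxide).
Forward: the allylic sulfone of nerol opens silylated (S)-2-methylglycidol to give the C11–C19 chain, and its isopropylidene end is cut down to the C19 methyl ester. The tetrahydrofuran closes first (step 9) and the lactone second (step 10); the butenolide ring is made separately by sulfoxide elimination and the halves are joined in the last step.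
Enabling feature: the C–O bonds at C15 (ring oxygen) and C16 (lactone oxygen) correspond to a same-face addition to a C15=C16 double bond with C14 and C17 cis, which is the Z alkene that nerol supplies. The C12 oxygen is a tertiary alcohol three carbons from C15, so a perrhenate ester at C12 can deliver both oxygens as the tetrahydrofuran ring forms.
Stereochemistry: C12 comes from the chiral pool and none of its bonds is ever broken. C15 is set in step 9 under control of C12 (trans ring), and C16 follows from syn addition to the Z alkene. E-C7=C8 comes from oxidation of the E-methyl of an isopropylidene unit, and E-C10=C11 from syn hydrostannation of an alkyne.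

Key step: step 9

Assumption: the sulfonyl-bearing carbon of 6–9 (both epimers) and the α-carbon of 25 and 26 (racemic) are drawn without configuration because these centres do not survive; 1, 4, 22 and 24 are bought.

Step 1
Reactants: 1 nerol
Product: 2 neryl bromide
Conditions: PBr3, pyridine (cat.), Et2O, −10 °C
Reagents that add atoms: phosphorus tribromide, BrP(Br)Br
Why: Bromination of a primary allylic alcohol with PBr3 (SN2 on the bromophosphite) at low temperature is the standard route to neryl bromide and should not disturb the Z-trisubstituted alkene.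

Step 2
Reactants: 2 neryl bromide
Product: 3 neryl phenyl sulfone
Conditions: PhSO2Na, DMF, rt
Reagents that add atoms: sodium benzenesulfinate, [Na+].[O-]S(=O)c1ccccc1
Why: S-alkylation of the sulfinate by the allylic bromide (SN2) in DMF should give the allylic sulfone with the Z geometry retained.

Step 3
Reactants: 4 (S)-2-methylglycidol
Product: 5 tert-butyl{[(2R)-2-methyloxiran-2-yl]methoxy}diphenylsilane
Conditions: TBDPSCl, imidazole, CH2Cl2, 0 °C → rt
Reagents that add atoms: tert-butyl(chloro)diphenylsilane, CC(C)(C)[Si](Cl)(c1ccccc1)c1ccccc1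
Why: Imidazole-promoted silylation of the primary alcohol leaves the epoxide and its quaternary stereocentre untouched; the descriptor changes from S to R only because silicon raises the CIP rank of the CH2O arm.

Step 4
Reactants: 3 neryl phenyl sulfone; 5 silylated epoxide
Product: 6 (2R,5Z)-1-{[tert-butyl(diphenyl)silyl]oxy}-2,6,10-trimethyl-4-(phenylsulfonyl)undeca-5,9-dien-2-ol
Conditions: n-BuLi, THF/HMPA, −78 °C; then 5, −78 °C → rt
Reagents that add atoms: none
Why: The lithiated allylic sulfone reacts through its α-carbon and opens the 2,2-disubstituted epoxide at the unsubstituted CH2 (SN2 epoxide opening), so C12 keeps its configuration and the Z alkene stays in place; the new sulfonyl-bearing carbon forms as both epimers, which does not matter because it becomes CH2 in step 6.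

Step 5
Reactants: 6 hydroxy sulfone
Product: 8 (4Z,8R)-9-{[tert-butyl(diphenyl)silyl]oxy}-8-hydroxy-4,8-dimethyl-6-(phenylsulfonyl)non-4-enal, via sulfonyl triol 7 (not isolated)
Conditions: OsO4 (cat.), NaIO4, 2,6-lutidine, dioxane/H2O, rt
Reagents that add atoms: osmium tetroxide, O=[Os](=O)(=O)=O; sodium periodate, [Na+].[O-]I(=O)(=O)=O
Why: Lemieux–Johnson cleavage, in which osmium tetroxide should pick the electron-rich, unhindered isopropylidene alkene over the alkene that is deactivated and shielded by the allylic sulfonyl group, and periodate cleaves glycol 7 to the aldehyde.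

Step 6
Reactants: 8 sulfonyl aldehyde
Product: 10 (2R,5Z)-1-{[tert-butyl(diphenyl)silyl]oxy}-2,6-dimethylnon-5-ene-2,9-diol, via sulfonyl alcohol 9 (not isolated)
Conditions: PdCl2(dppp) (cat.), LiBHEt3 (excess), THF, 0 °C
Reagents that add atoms: none
Why: Super-Hydride reduces the aldehyde at once and then serves as hydride donor in the Pd(0)/dppp-catalysed hydrogenolysis of the allylic sulfone (π-allyl palladium intermediate), a reaction known to put hydrogen on the carbon that carried sulfur and to leave the position and Z geometry of a trisubstituted alkene unchanged.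

Step 7
Reactants: 10 diol
Product: 12 (4Z,8R)-9-{[tert-butyl(diphenyl)silyl]oxy}-8-hydroxy-4,8-dimethylnon-4-enoic acid, via hydroxy aldehyde 11 (not isolated)
Conditions: TEMPO (cat.), PhI(OAc)2, MeCN/H2O, rt
Reagents that add atoms: water, O
Why: Oxoammonium (TEMPO/PhI(OAc)2) oxidation of the primary alcohol in wet acetonitrile proceeds through the aldehyde hydrate to the acid and should leave the tertiary alcohol, the alkene and the silyl ether alone.

Step 8
Reactants: 12 hydroxy acid
Product: 13 methyl (4Z,8R)-9-{[tert-butyl(diphenyl)silyl]oxy}-8-hydroxy-4,8-dimethylnon-4-enoate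
Conditions: TMSCHN2, PhMe/MeOH, 0 °C
Reagents that add atoms: trimethylsilyldiazomethane, C[Si](C)(C)C=[N+]=[N-]
Why: Diazoalkane esterification with trimethylsilyldiazomethane in methanol is neutral and specific for the carboxylic acid, so the tertiary alcohol stays free for step 9.

Step 9
Reactants: 13 (R,Z)-hydroxy ester
Product: 16 methyl (4S)-4-hydroxy-4-[(2R,5R)-5-({[tert-butyl(diphenyl)silyl]oxy}methyl)-5-methyloxolan-2-yl]pentanoate, via perrhenate ester 14 (not isolated), via rhenium(V) alkoxide 15 (not isolated)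
Conditions: Re2O7, 2,6-lutidine, CH2Cl2, rt, dark; then aq. NaHCO3/H2O2, 0 °C
Reagents that add atoms: dirhenium heptoxide, O=[Re](=O)(=O)O[Re](=O)(=O)=O
Why: The C12 tertiary alcohol exchanges onto rhenium to give alkyl perrhenate 14, whose O–Re=O unit adds to one face of the C15=C16 alkene in a concerted (3+2) fashion (closest known reaction type: Re(VII) syn-oxidative cyclisation of bishomoallylic alcohols to trans-tetrahydrofuranyl carbinols), and oxidative hydrolysis of rhenium(V) alkoxide 15 frees the C16 alcohol. The tetrahydrofuran closes 5-exo with respect to the alkene, the alkoxide oxygen going to the near carbon C15 and an oxo oxygen to C16. C15 is controlled by the existing C12 centre: in the cyclic transition state the bulkier CH2OTBDPS arm should take the pseudo-equatorial site and the methyl the pseudo-axial one, which puts that arm trans to the C16 side chain on the ring and gives 15R. C16 is controlled by the alkene geometry, since delivery of both oxygens to the same face of the Z alkene taken from nerol fixes the 15R,16S relationship. The step needs face selectivity (trans over cis ring), which rests on the size difference between CH2OTBDPS and CH3 at C12, and chemoselectivity, which rests on there being no second alkene for a C16 perrhenate to attack (C19 is an ester) and no allylic alcohol that rhenium could transpose (C11 is a saturated silyl ether), with 2,6-lutidine buffering the perrhenic acid.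

Step 10
Reactants: 16 tetrahydrofuranyl hydroxy ester
Product: 17 (5S)-5-[(2R,5R)-5-({[tert-butyl(diphenyl)silyl]oxy}methyl)-5-methyloxolan-2-yl]-5-methyloxolan-2-one
Conditions: TsOH·H2O (cat.), CH2Cl2, rt
Reagents that add atoms: none
Why: Acid-catalysed lactonisation (intramolecular transesterification) of the tertiary γ-hydroxy ester is favoured by the gem-disubstitution and exchanges only the acyl C–O bond, so C16 keeps its configuration.

Step 11
Reactants: 17 silyl ether lactone
Product: 18 (5S)-5-[(2R,5R)-5-(hydroxymethyl)-5-methyloxolan-2-yl]-5-methyloxolan-2-one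
Conditions: TBAF, AcOH, THF, rt
Reagents that add atoms: none
Why: Fluoride-mediated desilylation of the primary TBDPS ether, buffered with acetic acid so that the lactone is not opened.

Step 12
Reactants: 18 primary alcohol
Product: 19 (2R,5R)-2-methyl-5-[(2S)-2-methyl-5-oxooxolan-2-yl]oxolane-2-carbaldehyde
Conditions: Dess–Martin periodinane, CH2Cl2, rt
Reagents that add atoms: none
Why: Dess–Martin oxidation of the primary alcohol gives an aldehyde that has no α-hydrogen and therefore cannot epimerise at C12.

Step 13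
Reactants: 19 aldehyde
Product: 20 (5S)-5-[(2R,5R)-5-ethynyl-5-methyloxolan-2-yl]-5-methyloxolan-2-one
Conditions: dimethyl (1-diazo-2-oxopropyl)phosphonate, K2CO3, MeOH, 0 °C → rt
Reagents that add atoms: dimethyl (1-diazo-2-oxopropyl)phosphonate, CC(=O)C(=[N+]=[N-])P(=O)(OC)OC
Why: Seyferth–Gilbert homologation with the Ohira–Bestmann reagent converts the non-enolisable aldehyde into the terminal alkyne under mild carbonate conditions, and the γ,γ-disubstituted lactone is favoured over its methanolysis product.

Step 14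
Reactants: 20 alkyne
Product: 21 (5S)-5-methyl-5-{(2R,5R)-5-methyl-5-[(E)-2-(tributylstannyl)ethenyl]oxolan-2-yl}oxolan-2-one
Conditions: Bu3SnH, PdCl2(PPh3)2 (cat.), THF, 0 °C → rt
Reagents that add atoms: tributyltin hydride, CCCC[SnH](CCCC)CCCC
Why: Palladium-catalysed syn hydrostannation places tin on the terminal carbon, because the fully substituted propargylic centre blocks the internal position, and so should give the E-alkenylstannane.

Step 15
Reactants: 22 3-bromodihydrofuran-2(3H)-one
Product: 23 3-(phenylsulfanyl)dihydrofuran-2(3H)-one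
Conditions: PhSH, Et3N, CH2Cl2, 0 °C → rt
Reagents that add atoms: thiophenol, Sc1ccccc1
Why: SN2 displacement of the α-bromide of the lactone by thiophenolate.

Step 16
Reactants: 23 α-phenylsulfanyl lactone; 24 5-bromo-2-methylpent-2-ene
Product: 25 3-(4-methylpent-3-en-1-yl)-3-(phenylsulfanyl)dihydrofuran-2(3H)-one
Conditions: LDA, THF/HMPA, −78 °C; then 24, −78 °C → rt
Reagents that add atoms: none
Why: Alkylation of the sulfur-stabilised lactone enolate with the primary bromide (SN2, favoured over elimination for this soft, weakly basic enolate); the new quaternary centre is racemic and is removed in step 17.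

Step 17
Reactants: 25 alkylated sulfide
Product: 27 3-(4-methylpent-3-en-1-yl)furan-2(5H)-one, via sulfoxide 26 (not isolated)
Conditions: mCPBA (1 equiv), CH2Cl2, −78 °C; aq. NaHCO3 wash; then PhMe, 110 °C
Reagents that add atoms: none
Why: Sulfide oxidation with one equivalent of peracid at −78 °C is much faster than epoxidation of the trisubstituted alkene, and thermal syn elimination of sulfoxide 26 should give the endocyclic conjugated butenolide, as is usual for α-alkyl-α-sulfinyl butyrolactones.

Step 18
Reactants: 27 butenolide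
Product: 28 3-[(3E)-5-hydroxy-4-methylpent-3-en-1-yl]furan-2(5H)-one
Conditions: SeO2 (cat.), t-BuOOH, salicylic acid (cat.), CH2Cl2, rt
Reagents that add atoms: selenium dioxide, O=[Se]=O; tert-butyl hydroperoxide, CC(C)(C)OO
Why: Riley-type allylic oxidation (ene reaction, then [2,3]-sigmatropic shift) attacks the E-methyl group of the electron-rich isopropylidene unit and so should give the E-allylic alcohol, while the electron-poor butenolide alkene does not react.

Step 19
Reactants: 28 allylic alcohol
Product: 29 3-[(3E)-5-bromo-4-methylpent-3-en-1-yl]furan-2(5H)-one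
Conditions: CBr4, PPh3, CH2Cl2, 0 °C
Reagents that add atoms: carbon tetrabromide, BrC(Br)(Br)Br
Why: Appel bromination turns the primary allylic alcohol into the bromide under neutral conditions and without allylic transposition, keeping the E geometry.

Step 20
Reactants: 21 alkenylstannane; 29 allylic bromide
Product: 30 3-[(3E,6E)-4-methyl-7-{(2R,5R)-2-methyl-5-[(2S)-2-methyl-5-oxooxolan-2-yl]oxolan-2-yl}hepta-3,6-dien-1-yl]furan-2(5H)-one (CNP0301418.1)
Conditions: Pd2(dba)3 (cat.), AsPh3, degassed DMF, rt → 40 °C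
Reagents that add atoms: none
Why: Stille coupling, in which oxidative addition of the allylic bromide gives a π-allyl palladium species that should couple with the alkenylstannane at its unsubstituted CH2 terminus with retention of both alkene geometries, under neutral conditions that the butenolide and the lactone tolerate.

Compound list
1 | nerol, (2Z)-3,7-dimethylocta-2,6-dien-1-ol | OC/C=C(/C)CCC=C(C)C | starting material
2 | neryl bromide, (2Z)-1-bromo-3,7-dimethylocta-2,6-diene | BrC/C=C(/C)CCC=C(C)C | intermediate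
3 | neryl phenyl sulfone, {[(2Z)-3,7-dimethylocta-2,6-dien-1-yl]sulfonyl}benzene | O=S(=O)(C/C=C(/C)CCC=C(C)C)c1ccccc1 | intermediate
4 | (S)-2-methylglycidol | OC[C@@]1(C)CO1 | starting material
5 | tert-butyl{[(2R)-2-methyloxiran-2-yl]methoxy}diphenylsilane | CC(C)(C)[Si](c1ccccc1)(c1ccccc1)OC[C@@]1(C)CO1 | intermediate
6 | (2R,5Z)-1-{[tert-butyl(diphenyl)silyl]oxy}-2,6,10-trimethyl-4-(phenylsulfonyl)undeca-5,9-dien-2-ol (both C4 epimers) | CC(C)(C)[Si](c1ccccc1)(c1ccccc1)OC[C@@](O)(C)CC(S(=O)(=O)c1ccccc1)/C=C(/C)CCC=C(C)C | intermediate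
7 | (2R,5Z)-1-{[tert-butyl(diphenyl)silyl]oxy}-2,6,10-trimethyl-4-(phenylsulfonyl)undec-5-ene-2,9,10-triol (not isolated) | CC(C)(C)[Si](c1ccccc1)(c1ccccc1)OC[C@@](O)(C)CC(S(=O)(=O)c1ccccc1)/C=C(/C)CCC(O)C(C)(C)O | intermediate
8 | (4Z,8R)-9-{[tert-butyl(diphenyl)silyl]oxy}-8-hydroxy-4,8-dimethyl-6-(phenylsulfonyl)non-4-enal | CC(C)(C)[Si](c1ccccc1)(c1ccccc1)OC[C@@](O)(C)CC(S(=O)(=O)c1ccccc1)/C=C(/C)CCC=O | intermediate
9 | (2R,5Z)-1-{[tert-butyl(diphenyl)silyl]oxy}-2,6-dimethyl-4-(phenylsulfonyl)non-5-ene-2,9-diol (not isolated) | CC(C)(C)[Si](c1ccccc1)(c1ccccc1)OC[C@@](O)(C)CC(S(=O)(=O)c1ccccc1)/C=C(/C)CCCO | intermediate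
10 | (2R,5Z)-1-{[tert-butyl(diphenyl)silyl]oxy}-2,6-dimethylnon-5-ene-2,9-diol | CC(C)(C)[Si](c1ccccc1)(c1ccccc1)OC[C@@](O)(C)CC/C=C(/C)CCCO | intermediate
11 | (4Z,8R)-9-{[tert-butyl(diphenyl)silyl]oxy}-8-hydroxy-4,8-dimethylnon-4-enal (not isolated) | CC(C)(C)[Si](c1ccccc1)(c1ccccc1)OC[C@@](O)(C)CC/C=C(/C)CCC=O | intermediate
12 | (4Z,8R)-9-{[tert-butyl(diphenyl)silyl]oxy}-8-hydroxy-4,8-dimethylnon-4-enoic acid | CC(C)(C)[Si](c1ccccc1)(c1ccccc1)OC[C@@](O)(C)CC/C=C(/C)CCC(=O)O | intermediate
13 | methyl (4Z,8R)-9-{[tert-butyl(diphenyl)silyl]oxy}-8-hydroxy-4,8-dimethylnon-4-enoate | CC(C)(C)[Si](c1ccccc1)(c1ccccc1)OC[C@@](O)(C)CC/C=C(/C)CCC(=O)OC | intermediate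
14 | perrhenate ester of 13 at the C12 oxygen (not isolated) | CC(C)(C)[Si](c1ccccc1)(c1ccccc1)OC[C@@](O[Re](=O)(=O)=O)(C)CC/C=C(/C)CCC(=O)OC | intermediate
15 | dioxorhenium(V) alkoxide of 16 at the C16 oxygen (not isolated) | CC(C)(C)[Si](c1ccccc1)(c1ccccc1)OC[C@@]1(C)CC[C@H]([C@](O[Re](=O)=O)(C)CCC(=O)OC)O1 | intermediate
16 | methyl (4S)-4-hydroxy-4-[(2R,5R)-5-({[tert-butyl(diphenyl)silyl]oxy}methyl)-5-methyloxolan-2-yl]pentanoate | CC(C)(C)[Si](c1ccccc1)(c1ccccc1)OC[C@@]1(C)CC[C@H]([C@](O)(C)CCC(=O)OC)O1 | intermediate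
17 | (5S)-5-[(2R,5R)-5-({[tert-butyl(diphenyl)silyl]oxy}methyl)-5-methyloxolan-2-yl]-5-methyloxolan-2-one | CC(C)(C)[Si](c1ccccc1)(c1ccccc1)OC[C@@]1(C)CC[C@H]([C@]2(C)CCC(=O)O2)O1 | intermediate
18 | (5S)-5-[(2R,5R)-5-(hydroxymethyl)-5-methyloxolan-2-yl]-5-methyloxolan-2-one | OC[C@@]1(C)CC[C@H]([C@]2(C)CCC(=O)O2)O1 | intermediate
19 | (2R,5R)-2-methyl-5-[(2S)-2-methyl-5-oxooxolan-2-yl]oxolane-2-carbaldehyde | O=C[C@@]1(C)CC[C@H]([C@]2(C)CCC(=O)O2)O1 | intermediate
20 | (5S)-5-[(2R,5R)-5-ethynyl-5-methyloxolan-2-yl]-5-methyloxolan-2-one | C#C[C@@]1(C)CC[C@H]([C@]2(C)CCC(=O)O2)O1 | intermediate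
21 | (5S)-5-methyl-5-{(2R,5R)-5-methyl-5-[(E)-2-(tributylstannyl)ethenyl]oxolan-2-yl}oxolan-2-one | CCCC[Sn](CCCC)(CCCC)/C=C/[C@@]1(C)CC[C@H]([C@]2(C)CCC(=O)O2)O1 | intermediate
22 | 3-bromodihydrofuran-2(3H)-one (racemic) | O=C1OCCC1Br | starting material
23 | 3-(phenylsulfanyl)dihydrofuran-2(3H)-one (racemic) | O=C1OCCC1Sc1ccccc1 | intermediate
24 | 5-bromo-2-methylpent-2-ene | BrCCC=C(C)C | starting material
25 | 3-(4-methylpent-3-en-1-yl)-3-(phenylsulfanyl)dihydrofuran-2(3H)-one (racemic) | O=C1OCCC1(CCC=C(C)C)Sc1ccccc1 | intermediate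
26 | 3-(4-methylpent-3-en-1-yl)-3-(phenylsulfinyl)dihydrofuran-2(3H)-one (stereoisomer mixture, not isolated) | O=C1OCCC1(CCC=C(C)C)S(=O)c1ccccc1 | intermediate
27 | 3-(4-methylpent-3-en-1-yl)furan-2(5H)-one | O=C1OCC=C1CCC=C(C)C | intermediate
28 | 3-[(3E)-5-hydroxy-4-methylpent-3-en-1-yl]furan-2(5H)-one | O=C1OCC=C1CC/C=C(\C)CO | intermediate
29 | 3-[(3E)-5-bromo-4-methylpent-3-en-1-yl]furan-2(5H)-one | O=C1OCC=C1CC/C=C(\C)CBr | intermediate
30 | 3-[(3E,6E)-4-methyl-7-{(2R,5R)-2-methyl-5-[(2S)-2-methyl-5-oxooxolan-2-yl]oxolan-2-yl}hepta-3,6-dien-1-yl]furan-2(5H)-one | C/C(=C\CCC1=CCOC1=O)C/C=C/[C@@]1(C)CC[C@H]([C@]2(C)CCC(=O)O2)O1 | target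

Total step count: 20.
Longest linear sequence: 14 steps (steps 1, 2, 4–14 and 20, from nerol).

Steps most likely to fail

Step 9. The risk is poor face selectivity in the (3+2) addition, giving the cis ring beside the trans ring if CH2OTBDPS and CH3 at C12 differ too little in size, or ionisation and elimination of the tertiary perrhenate before it adds. The fallback replaces syn addition to the Z alkene by stereospecific anti opening of an E epoxide. It sets out from silyl epoxide 5, which is alkylated as in step 4 with geranyl phenyl sulfone F1 (from commercial geranyl bromide and sodium benzenesulfinate) to give the E-hydroxy sulfone F2. The operations of steps 5–8 then lead through the E-sulfonyl triol F3 to the E-sulfonyl aldehyde F4, through the E-sulfonyl alcohol F5 to the E-diol F6, through the E-hydroxy aldehyde F7 to the E-acid F8, and on to the E-methyl ester F9. Shi epoxidation of F9 with the enantiomer of the fructose-derived ketone (Oxone, K2CO3, MeCN/dimethoxymethane/buffer, 0 °C) should give the (S,S)-epoxy alcohol F10 under reagent control. Camphorsulfonic acid in CH2Cl2 then lets the C12 hydroxyl open the epoxide 5-exo at C15 with inversion, which fixes 15R,16S without relying on C12 for face selection. The sequence comes back to the route at hydroxy ester 16.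

Step 20. The risk is slow transmetalation of the hindered alkenylstannane, which gives the π-allyl palladium intermediate time for syn–anti isomerisation (loss of E geometry at C7=C8), coupling at its substituted terminus or homocoupling, and leaves the stannane open to protodestannylation. The fallback forms C10=C11 by cross-metathesis instead of forming C9–C10 by Stille coupling. It sets out from aldehyde 19, which is methylenated (Ph3P=CH2, THF, 0 °C) to the vinyl tetrahydrofuran F11, and from bromide 29, which is coupled with the small and fast tributyl(vinyl)stannane (Pd2(dba)3, AsPh3, DMF) to give the skipped diene F12. Cross-metathesis of F11 with F12 (Hoveyda–Grubbs second-generation catalyst, CH2Cl2, 40 °C) should join the two terminal alkenes E-selectively, since the trisubstituted C7=C8 alkene and the butenolide alkene are too hindered or too electron-poor to take part. The fallback comes back to the route at target 30.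

Step 6. The risk is capture of the π-allyl palladium intermediate by the freshly formed C19 alkoxide (or its borate) in place of hydride, with erosion of alkene position or geometry if hydride transfer is slowed. The fallback masks the chain end before the sulfone is removed. It sets out from hydroxy sulfone 6, which is osmylated without periodate (OsO4 cat., NMO, acetone/H2O) so that the reaction stops at triol 7. The glycol of 7 is then protected (2,2-dimethoxypropane, PPTS) as the sulfonyl acetonide F13, the isolated tertiary alcohol staying free. The Pd/LiBHEt3 reduction, now with only the hindered tertiary alkoxide present, should give the sulfone-free acetonide F14. Periodic acid in EtOAc cleaves the acetonide directly to hydroxy aldehyde 11, and Pinnick oxidation (NaClO2, NaH2PO4, 2-methyl-2-butene, t-BuOH/H2O) gives acid 12, where the route is rejoined.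

Further compounds
F1 | step 9 | geranyl phenyl sulfone, {[(2E)-3,7-dimethylocta-2,6-dien-1-yl]sulfonyl}benzene | O=S(=O)(C/C=C(\C)CCC=C(C)C)c1ccccc1
F2 | step 9 | (2R,5E)-1-{[tert-butyl(diphenyl)silyl]oxy}-2,6,10-trimethyl-4-(phenylsulfonyl)undeca-5,9-dien-2-ol | CC(C)(C)[Si](c1ccccc1)(c1ccccc1)OC[C@@](O)(C)CC(S(=O)(=O)c1ccccc1)/C=C(\C)CCC=C(C)C
F3 | step 9 | (2R,5E)-1-{[tert-butyl(diphenyl)silyl]oxy}-2,6,10-trimethyl-4-(phenylsulfonyl)undec-5-ene-2,9,10-triol | CC(C)(C)[Si](c1ccccc1)(c1ccccc1)OC[C@@](O)(C)CC(S(=O)(=O)c1ccccc1)/C=C(\C)CCC(O)C(C)(C)O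
F4 | step 9 | (4E,8R)-9-{[tert-butyl(diphenyl)silyl]oxy}-8-hydroxy-4,8-dimethyl-6-(phenylsulfonyl)non-4-enal | CC(C)(C)[Si](c1ccccc1)(c1ccccc1)OC[C@@](O)(C)CC(S(=O)(=O)c1ccccc1)/C=C(\C)CCC=O
F5 | step 9 | (2R,5E)-1-{[tert-butyl(diphenyl)silyl]oxy}-2,6-dimethyl-4-(phenylsulfonyl)non-5-ene-2,9-diol | CC(C)(C)[Si](c1ccccc1)(c1ccccc1)OC[C@@](O)(C)CC(S(=O)(=O)c1ccccc1)/C=C(\C)CCCO
F6 | step 9 | (2R,5E)-1-{[tert-butyl(diphenyl)silyl]oxy}-2,6-dimethylnon-5-ene-2,9-diol | CC(C)(C)[Si](c1ccccc1)(c1ccccc1)OC[C@@](O)(C)CC/C=C(\C)CCCO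
F7 | step 9 | (4E,8R)-9-{[tert-butyl(diphenyl)silyl]oxy}-8-hydroxy-4,8-dimethylnon-4-enal | CC(C)(C)[Si](c1ccccc1)(c1ccccc1)OC[C@@](O)(C)CC/C=C(\C)CCC=O
F8 | step 9 | (4E,8R)-9-{[tert-butyl(diphenyl)silyl]oxy}-8-hydroxy-4,8-dimethylnon-4-enoic acid | CC(C)(C)[Si](c1ccccc1)(c1ccccc1)OC[C@@](O)(C)CC/C=C(\C)CCC(=O)O
F9 | step 9 | methyl (4E,8R)-9-{[tert-butyl(diphenyl)silyl]oxy}-8-hydroxy-4,8-dimethylnon-4-enoate | CC(C)(C)[Si](c1ccccc1)(c1ccccc1)OC[C@@](O)(C)CC/C=C(\C)CCC(=O)OC
F10 | step 9 | methyl 3-[(2S,3S)-3-{(3R)-4-[tert-butyl(diphenyl)silyl]oxy-3-hydroxy-3-methylbutyl}-2-methyloxiran-2-yl]propanoate | CC(C)(C)[Si](c1ccccc1)(c1ccccc1)OC[C@@](O)(C)CC[C@@H]1O[C@@]1(C)CCC(=O)OC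
F11 | step 20 | (5S)-5-[(2R,5R)-5-ethenyl-5-methyloxolan-2-yl]-5-methyloxolan-2-one | C=C[C@@]1(C)CC[C@H]([C@]2(C)CCC(=O)O2)O1
F12 | step 20 | 3-[(3E)-4-methylhepta-3,6-dien-1-yl]furan-2(5H)-one | O=C1OCC=C1CC/C=C(\C)CC=C
F13 | step 6 | (2R,5Z)-1-{[tert-butyl(diphenyl)silyl]oxy}-2,6-dimethyl-4-(phenylsulfonyl)-8-(2,2,5,5-tetramethyl-1,3-dioxolan-4-yl)oct-5-en-2-ol | CC(C)(C)[Si](c1ccccc1)(c1ccccc1)OC[C@@](O)(C)CC(S(=O)(=O)c1ccccc1)/C=C(/C)CCC1OC(C)(C)OC1(C)C
F14 | step 6 | (2R,5Z)-1-{[tert-butyl(diphenyl)silyl]oxy}-2,6-dimethyl-8-(2,2,5,5-tetramethyl-1,3-dioxolan-4-yl)oct-5-en-2-ol | CC(C)(C)[Si](c1ccccc1)(c1ccccc1)OC[C@@](O)(C)CC/C=C(/C)CCC1OC(C)(C)OC1(C)C
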